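**Plan**

1. Ring numbering used throughout: C1 = ketone carbon, C2 = methyl-bearing alkene carbon, C3 = alkene CH, C4 = carbinol carbon, C5 = carbon bearing the geranylgeranyl chain (C1' = its first CH2), C6 = CH2. The target is (4S,5S), with hydroxyl and side chain cis.
2. Enabling feature: O4 lies gamma to the carbonyl carbon C1 (O4–C4–C5–C6–C1), so the hydroxy enone is the carbocyclic isomer of a gamma-butyrolactone (ring O4, C4, C5, C6, C1) whose C4 carries the C2=C3 alkene. A Z-lithiated C2 can reach C1 through the five-atom array C2=C3–C4–O4–C1, and O4 then leaves as the free hydroxyl.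
3. Retrosynthetic cuts, in order: C1–C2 (ring closure); the lactone C1–O4 bond (back to a 1,4-diol); C2–I and C3–H (from a C2≡C3 alkyne); C4–H (ynone reduction); C3–C4 (acyl–alkyne coupling); C5–C1' (enolate alkylation with geranylgeranyl bromide).
4. Forward: the acyclic C1–C6 chain is assembled on a succinate, the temporary lactone ring is closed, and the carbocycle C1–C6, the only ring of the target, is formed last by a lactone-to-cyclohexenone transacylation, without protecting groups.
5. Stereochemistry: C5 from an auxiliary-controlled (Evans) alkylation; C4 from a catalyst-controlled (Noyori) ynone reduction; Z-C2=C3 from hydroxyl-directed trans-hydroalumination; the all-E chain from geranylgeraniol. The trans-lactone maps onto the cis-hydroxy/alkyl enone.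

Key step: step 9

Remark: geranylgeranyl bromide is assumed to be made fresh from commercial (2E,6E,10E)-geranylgeraniol and used crude, because the allylic bromide does not store well.

**Route**

Step 1
Reactants: 1 (2E,6E,10E)-geranylgeraniol
Product: 2 (2E,6E,10E)-geranylgeranyl bromide
Conditions: PBr3 (0.4 equiv), Et2O, 0 °C; used crude
Reagents that add atoms: phosphorus tribromide, BrP(Br)Br
Why: Bromination of the primary allylic alcohol through its phosphite ester is an SN2-type displacement that should proceed at 0 °C without allylic transposition or loss of E geometry.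

Step 2
Reactants: 3 mono-tert-butyl succinate (4-tert-butoxy-4-oxobutanoic acid); 4 (S)-4-benzyl-1,3-oxazolidin-2-one
Product: 5 tert-butyl 4-[(4S)-4-benzyl-2-oxo-1,3-oxazolidin-3-yl]-4-oxobutanoate
Conditions: DCC, DMAP (cat.), CH2Cl2, 0 °C to rt
Reagents that add atoms: none
Why: DMAP-catalysed carbodiimide (Steglich-type) N-acylation of the oxazolidinone by the free acid should give the imide and leave the tert-butyl ester untouched.

Step 3
Reactants: 5 succinate imide; 2 geranylgeranyl bromide
Product: 7 tert-butyl (3S,5E,9E,13E)-3-{[(4S)-4-benzyl-2-oxo-1,3-oxazolidin-3-yl]carbonyl}-6,10,14,18-tetramethylnonadeca-5,9,13,17-tetraenoate (alkylated imide), via sodium Z-enolate 6 (not isolated)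
Conditions: NaN(SiMe3)2, THF, −78 °C; then 2, −78 to −40 °C
Reagents that add atoms: none
Why: Evans asymmetric alkylation: the chelated Z-sodium enolate forms at the more acidic imide alpha-position and should be alkylated by the allylic bromide on the face opposite the benzyl group, which sets (S)-C5 of the target.

Step 4
Reactants: 7 alkylated imide
Product: 8 tert-butyl (3S,5E,9E,13E)-3-[(ethylsulfanyl)carbonyl]-6,10,14,18-tetramethylnonadeca-5,9,13,17-tetraenoate (thioester)
Conditions: EtSH, n-BuLi, THF, 0 °C (gives LiSEt); then 7, 0 °C to rt; aq NH4Cl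
Reagents that add atoms: ethanethiol, used as lithium ethanethiolate made in the flask with n-BuLi, CCS
Why: Thiolysis of the N-acyloxazolidinone: the soft thiolate should attack only the exocyclic imide carbonyl, giving the thioester without epimerisation and returning the auxiliary, while the tert-butyl ester is inert.

Step 5
Reactants: 8 thioester; 9 propyne
Product: 10 tert-butyl (3S,5E,9E,13E)-3-(but-2-ynoyl)-6,10,14,18-tetramethylnonadeca-5,9,13,17-tetraenoate (ynone)
Conditions: propyne (excess, solution in DMF), PdCl2(dppf) (cat.), tri(2-furyl)phosphine (cat.), CuI (1.5 equiv), Et3N, DMF, 50 °C, sealed vessel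
Reagents that add atoms: none
Why: Thioester–alkyne coupling of the Fukuyama/acyl-Sonogashira type: zerovalent palladium inserts into the acyl–sulfur bond, the copper acetylide of propyne transmetalates and reductive elimination should give the ynone, while copper binds the released thiolate.

Step 6
Reactants: 10 ynone
Product: 11 tert-butyl (3S,5E,9E,13E)-3-[(1S)-1-hydroxybut-2-yn-1-yl]-6,10,14,18-tetramethylnonadeca-5,9,13,17-tetraenoate (propargylic alcohol)
Conditions: Ru[(S,S)-TsDPEN](p-cymene) (amido complex pre-formed from RuCl[(S,S)-TsDPEN](p-cymene) and KOH, cat.), i-PrOH, rt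
Reagents that add atoms: none
Why: Noyori asymmetric transfer hydrogenation of an alkynyl ketone is catalyst-controlled; by analogy with simple alkynyl ketones the (S,S)-catalyst should give the (S)-carbinol at C4 regardless of the neighbouring stereocentre, and the base-free conditions spare the alkyne, the alkenes, the ester and the alpha-stereocentre.

Step 7
Reactants: 11 propargylic alcohol
Product: 13 (2Z,4S,5S)-2-iodo-5-[(2E,6E,10E)-3,7,11,15-tetramethylhexadeca-2,6,10,14-tetraen-1-yl]hept-2-ene-4,7-diol (iodo diol), via cyclic alkenylaluminate 12 (not isolated)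
Conditions: NaAlH2(OCH2CH2OMe)2 (Red-Al, 3 equiv), THF, 0 °C to rt; EtOAc, 0 °C; then I2, THF, −78 °C; aq Na2S2O3 and Rochelle salt
Reagents that add atoms: iodine, [I][I]
Why: Alkoxide-directed trans-hydroalumination of the propargylic alcohol places aluminium on the distal carbon C2 in a five-membered oxaaluminacycle and hydride on C3, so iodinolysis with retention should give only the Z-iodoalkene (iodine cis to C4), while the same reagent reduces the tert-butyl ester to the primary alcohol.

Step 8
Reactants: 13 iodo diol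
Product: 16 (4S,5S)-5-[(1Z)-2-iodoprop-1-en-1-yl]-4-[(2E,6E,10E)-3,7,11,15-tetramethylhexadeca-2,6,10,14-tetraen-1-yl]oxolan-2-one (trans-lactone), via hydroxy aldehyde 14 (not isolated), via lactol 15 (not isolated)
Conditions: TEMPO (cat.), PhI(OAc)2 (2.5 equiv), CH2Cl2, rt
Reagents that add atoms: none
Why: Oxoammonium-mediated oxidative lactonisation of a 1,4-diol: the primary alcohol should be oxidised selectively, the aldehyde is trapped by the C4 hydroxyl as a lactol, and the lactol is oxidised to the gamma-lactone, so O4 becomes the ring oxygen and neither stereocentre is touched.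

Step 9
Reactants: 16 trans-lactone
Product: 20 (4S,5S)-4-hydroxy-2-methyl-5-[(2E,6E,10E)-3,7,11,15-tetramethylhexadeca-2,6,10,14-tetraen-1-yl]cyclohex-2-en-1-one (target), via alkenyllithium 17 (not isolated), via bridged lithium alkoxide 18 (not isolated), via lithium alkoxide of the target 19 (not isolated)
Conditions: t-BuLi (2.0 equiv, slow addition), THF/Et2O/pentane 4:1:1, high dilution, −100 °C then −78 °C; sat. aq NH4Cl, −78 °C to rt
Reagents that add atoms: none
Why: Proposed new method: iodine–lithium exchange, which at −100 °C should outrun attack of t-BuLi on the lactone and alpha-deprotonation, gives the Z-alkenyllithium 17, whose C2 carbanion lobe lies in the alkene plane cis to C4 and is held over the lactone carbon C1; addition to C1=O gives the bridged 1-oxido-7-oxabicyclo[2.2.1]hept-2-ene 18, which collapses by expelling its only leaving group, the bridging O4, to give alkoxide 19 and, on protonation, the free gamma-hydroxy enone. The closest known reaction types are the anionic homo-Fries (1,4 O-to-C acyl) migration of ortho-lithiobenzyl and Z-3-lithioallyl esters and the Parham-type cyclisation of alkenyllithiums onto esters and Weinreb amides; what is new is a lactone as the acyl group, so that the migration becomes a lactone-to-carbocycle ring transformation through a strained bridged hemiketal, whose cost should be met by the strongly exothermic C–C bond formation and the strain-relieving C–O cleavage that follows. The carbocycle C1–C6 closes in a 6-exo-trig mode (C1=O exocyclic), and the same bond closes the transient oxolene ring C1–C2=C3–C4–O4 in a 5-exo-trig mode. No new stereocentre is formed: C4 and C5 are carried over from the trans-lactone, which becomes the cis-4-hydroxy-5-alkyl enone because O4 changes from ring member to substituent. The step needs carbonyl addition to win over intramolecular proton transfer from C6–H and over intermolecular attack on the product enone; the Z geometry fixed in step 7, the short five-atom reach of C2 to C1 along a near Bürgi–Dunitz trajectory, high dilution and slow addition of exactly two equivalents of t-BuLi should secure this.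

**Compound list**

1 | (2E,6E,10E)-geranylgeraniol | CC(C)=CCC/C(C)=C/CC/C(C)=C/CC/C(C)=C/CO | starting material
2 | (2E,6E,10E)-geranylgeranyl bromide | CC(C)=CCC/C(C)=C/CC/C(C)=C/CC/C(C)=C/CBr | intermediate
3 | mono-tert-butyl succinate | CC(C)(C)OC(=O)CCC(=O)O | starting material
4 | (S)-4-benzyl-1,3-oxazolidin-2-one | O=C1N[C@@H](Cc2ccccc2)CO1 | starting material
5 | tert-butyl 4-[(4S)-4-benzyl-2-oxo-1,3-oxazolidin-3-yl]-4-oxobutanoate | CC(C)(C)OC(=O)CCC(=O)N1[C@@H](Cc2ccccc2)COC1=O | intermediate
6 | sodium Z-enolate of 5 | [Na+].[O-]/C(=C\CC(=O)OC(C)(C)C)N1[C@@H](Cc2ccccc2)COC1=O | intermediate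
7 | tert-butyl (3S,5E,9E,13E)-3-{[(4S)-4-benzyl-2-oxo-1,3-oxazolidin-3-yl]carbonyl}-6,10,14,18-tetramethylnonadeca-5,9,13,17-tetraenoate | CC(C)=CCC/C(C)=C/CC/C(C)=C/CC/C(C)=C/C[C@@H](CC(=O)OC(C)(C)C)C(=O)N1[C@@H](Cc2ccccc2)COC1=O | intermediate
8 | tert-butyl (3S,5E,9E,13E)-3-[(ethylsulfanyl)carbonyl]-6,10,14,18-tetramethylnonadeca-5,9,13,17-tetraenoate | CC(C)=CCC/C(C)=C/CC/C(C)=C/CC/C(C)=C/C[C@@H](CC(=O)OC(C)(C)C)C(=O)SCC | intermediate
9 | propyne | CC#C | starting material
10 | tert-butyl (3S,5E,9E,13E)-3-(but-2-ynoyl)-6,10,14,18-tetramethylnonadeca-5,9,13,17-tetraenoate | CC(C)=CCC/C(C)=C/CC/C(C)=C/CC/C(C)=C/C[C@@H](CC(=O)OC(C)(C)C)C(=O)C#CC | intermediate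
11 | tert-butyl (3S,5E,9E,13E)-3-[(1S)-1-hydroxybut-2-yn-1-yl]-6,10,14,18-tetramethylnonadeca-5,9,13,17-tetraenoate | CC(C)=CCC/C(C)=C/CC/C(C)=C/CC/C(C)=C/C[C@@H](CC(=O)OC(C)(C)C)[C@H](O)C#CC | intermediate
12 | cyclic alkenylaluminate (idealised formula: aluminium bound to C2 and O4 in a five-membered ring, two 2-methoxyethoxy ligands, primary alkoxide, sodium counter-ions) | CC(C)=CCC/C(C)=C/CC/C(C)=C/CC/C(C)=C/C[C@@H](CC[O-])[C@@H]1O[Al-](OCCOC)(OCCOC)C(C)=C1.[Na+].[Na+] | intermediate
13 | (2Z,4S,5S)-2-iodo-5-[(2E,6E,10E)-3,7,11,15-tetramethylhexadeca-2,6,10,14-tetraen-1-yl]hept-2-ene-4,7-diol | CC(C)=CCC/C(C)=C/CC/C(C)=C/CC/C(C)=C/C[C@@H](CCO)[C@H](O)/C=C(/C)I | intermediate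
14 | (3S,4S,5Z)-4-hydroxy-6-iodo-3-[(2E,6E,10E)-3,7,11,15-tetramethylhexadeca-2,6,10,14-tetraen-1-yl]hept-5-enal | CC(C)=CCC/C(C)=C/CC/C(C)=C/CC/C(C)=C/C[C@@H](CC=O)[C@H](O)/C=C(/C)I | intermediate
15 | (4S,5S)-5-[(1Z)-2-iodoprop-1-en-1-yl]-4-[(2E,6E,10E)-3,7,11,15-tetramethylhexadeca-2,6,10,14-tetraen-1-yl]oxolan-2-ol (lactol, both anomers) | CC(C)=CCC/C(C)=C/CC/C(C)=C/CC/C(C)=C/C[C@H]1CC(O)O[C@@H]1/C=C(/C)I | intermediate
16 | (4S,5S)-5-[(1Z)-2-iodoprop-1-en-1-yl]-4-[(2E,6E,10E)-3,7,11,15-tetramethylhexadeca-2,6,10,14-tetraen-1-yl]oxolan-2-one (trans) | CC(C)=CCC/C(C)=C/CC/C(C)=C/CC/C(C)=C/C[C@H]1CC(=O)O[C@@H]1/C=C(/C)I | intermediate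
17 | Z-alkenyllithium derived from 16 (lithium in place of iodine) | CC(C)=CCC/C(C)=C/CC/C(C)=C/CC/C(C)=C/C[C@H]1CC(=O)O[C@@H]1/C=C(/C)[Li] | intermediate
18 | lithium 2-methyl-5-geranylgeranyl-7-oxabicyclo[2.2.1]hept-2-en-1-olate (bridged hemiketal alkoxide, side chain syn to the oxygen bridge) | CC(C)=CCC/C(C)=C/CC/C(C)=C/CC/C(C)=C/C[C@H]1C[C@@]2([O-])O[C@@H]1C=C2C.[Li+] | intermediate
19 | lithium alkoxide of the target | CC(C)=CCC/C(C)=C/CC/C(C)=C/CC/C(C)=C/C[C@H]1CC(=O)C(C)=C[C@H]1[O-].[Li+] | intermediate
20 | (4S,5S)-4-hydroxy-2-methyl-5-[(2E,6E,10E)-3,7,11,15-tetramethylhexadeca-2,6,10,14-tetraen-1-yl]cyclohex-2-en-1-one | CC(C)=CCC/C(C)=C/CC/C(C)=C/CC/C(C)=C/C[C@H]1CC(=O)C(C)=C[C@H]1O | target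

**Step count and risks**

Total steps: 9. Longest linear sequence: 8 (steps 2 to 9; step 1 is a one-step branch that joins at step 3).

Steps most likely to fail:

Step 9 (proposed new method). The alkenyllithium may be quenched by intramolecular proton transfer from the lactone alpha-CH2 before it adds. The strain of the bridged intermediate may slow closure enough for intermolecular addition to the lactone or to the product enone to take over. Fallback with known chemistry, from 16: the lactone is opened with AlMe3 and MeNHOMe·HCl in CH2Cl2 at 0 °C to the hydroxy Weinreb amide F1. This is silylated at once with TESOTf and 2,6-lutidine at −78 °C to the triethylsilyl ether F2. Treatment of F2 with t-BuLi in THF at −78 °C should give iodine–lithium exchange and a Parham-type 6-exo-trig acylation by the Weinreb amide, forming the silyl-protected enone F3. HF·pyridine in THF/pyridine at 0 °C then removes the silyl group and the route comes back at 20.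

Step 7. The hydroalumination may stall or lose regiocontrol while the ester is being reduced in the same flask. During the iodine quench, electrophilic iodine may also react with the trisubstituted alkenes, assisted by the neighbouring alkoxides (iodoetherification). Fallback, from 10: conjugate hydroiodination of the ynone with NaI in AcOH at rt should give the Z-beta-iodo enone F4. Reduction with (R)-Me-CBS oxazaborolidine and catecholborane in toluene at −78 °C, with the iodoalkenyl group acting as the large substituent, should give the (S)-allylic alcohol F5. A catalytic amount of camphorsulfonic acid in CH2Cl2 at rt then lactonises the gamma-hydroxy tert-butyl ester, and the route comes back at 16 without passing through 11 and 13.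

Step 5. The alpha-stereocentre may epimerise, or the propynyl ketone may isomerise to an allenyl ketone, under amine base at 50 °C. The volatile alkyne may also couple slowly or homocouple. Fallback, from 7: the auxiliary is removed with LiOH and H2O2 in THF/H2O at 0 °C to give the acid F6. Coupling with MeNHOMe·HCl using EDC·HCl, HOBt and i-Pr2NEt in CH2Cl2 gives the Weinreb amide F7. Addition of prop-1-ynylmagnesium bromide in THF at −20 to 0 °C then gives the ynone through the stable chelated tetrahedral intermediate, and the route comes back at 10.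

Further compounds
F1 | step 9 | (3S,4S,5Z)-4-hydroxy-6-iodo-N-methoxy-N-methyl-3-[(2E,6E,10E)-3,7,11,15-tetramethylhexadeca-2,6,10,14-tetraen-1-yl]hept-5-enamide | CC(C)=CCC/C(C)=C/CC/C(C)=C/CC/C(C)=C/C[C@@H](CC(=O)N(C)OC)[C@H](O)/C=C(/C)I
F2 | step 9 | (3S,4S,5Z)-6-iodo-N-methoxy-N-methyl-3-[(2E,6E,10E)-3,7,11,15-tetramethylhexadeca-2,6,10,14-tetraen-1-yl]-4-(triethylsilyloxy)hept-5-enamide | CC(C)=CCC/C(C)=C/CC/C(C)=C/CC/C(C)=C/C[C@@H](CC(=O)N(C)OC)[C@H](O[Si](CC)(CC)CC)/C=C(/C)I
F3 | step 9 | (4S,5S)-2-methyl-5-[(2E,6E,10E)-3,7,11,15-tetramethylhexadeca-2,6,10,14-tetraen-1-yl]-4-(triethylsilyloxy)cyclohex-2-en-1-one | CC(C)=CCC/C(C)=C/CC/C(C)=C/CC/C(C)=C/C[C@H]1CC(=O)C(C)=C[C@H]1O[Si](CC)(CC)CC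
F4 | step 7 | tert-butyl (3S,5E,9E,13E)-3-[(2Z)-3-iodobut-2-enoyl]-6,10,14,18-tetramethylnonadeca-5,9,13,17-tetraenoate | CC(C)=CCC/C(C)=C/CC/C(C)=C/CC/C(C)=C/C[C@@H](CC(=O)OC(C)(C)C)C(=O)/C=C(/C)I
F5 | step 7 | tert-butyl (3S,5E,9E,13E)-3-[(1S,2Z)-1-hydroxy-3-iodobut-2-en-1-yl]-6,10,14,18-tetramethylnonadeca-5,9,13,17-tetraenoate | CC(C)=CCC/C(C)=C/CC/C(C)=C/CC/C(C)=C/C[C@@H](CC(=O)OC(C)(C)C)[C@H](O)/C=C(/C)I
F6 | step 5 | (2S,4E,8E,12E)-2-(2-tert-butoxy-2-oxoethyl)-5,9,13,17-tetramethyloctadeca-4,8,12,16-tetraenoic acid | CC(C)=CCC/C(C)=C/CC/C(C)=C/CC/C(C)=C/C[C@@H](CC(=O)OC(C)(C)C)C(=O)O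
F7 | step 5 | tert-butyl (3S,5E,9E,13E)-3-[methoxy(methyl)carbamoyl]-6,10,14,18-tetramethylnonadeca-5,9,13,17-tetraenoate | CC(C)=CCC/C(C)=C/CC/C(C)=C/CC/C(C)=C/C[C@@H](CC(=O)OC(C)(C)C)C(=O)N(C)OC
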